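You asked for a quick number, and your hunch was that a long wait, 10 d, would carry the excess of right-handed substrate as high as one liked.

| flask | left-handed substrate | right-handed substrate | protic impurity | solid reagent | catalyst | remark | time |
|---|---|---|---|---|---|---|---|
| grey | 22 mM | 22 mM | 6.6 mM | 37 mM | 0.11 mM | run made earlier |  |
| red | 22 mM | 22 mM | 6.6 mM | 58 mM | 0.11 mM | run made earlier |  |
| flask | 22 mM | 22 mM | 6.60 mM | 26.4 mM | 0.11 mM |  | 10 d |

- grey (time / d: right-handed substrate / %, left-handed substrate / %): 0.625: 46, 47; 1.67: 42, 39; 3.00: 38, 29; 8.00: 23, 6
- red (time / d: right-handed substrate / %, left-handed substrate / %): 2.08: 39, 34; 4.00: 29, 15; 6.00: 16, 0; 8.00: 0, 0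

(each reading ± 2 percentage points)

- whether the excess of right-handed substrate over left-handed substrate among what is left of the two reaches 99% by 10 d (no / yes)
- the highest excess of right-handed substrate over left-handed substrate among what is left of the two up to 10 d

- catalyst is single-handed; left-handed substrate and right-handed substrate are mirror images of each other, charged as a racemate, each of them at the stated concentration
- solid reagent is a solid; its amount is given per volume of the solution
- at the start none of the solid reagent is in solution

I began with a subtraction. I took [solid reagent] less [protic impurity], over [left-handed substrate] plus [right-handed substrate], each as charged, which for your flask gave 45.0%. I called this share of the substrates that the reagent can convert, one equivalent each, once the impurity has taken its own equivalent, the reagent budget.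

The grey run gave one comparison: its budget was 69.1%, and its last reading showed 71.0% converted, inside the scatter. The budget of the red run was 117%, and by 8.00 d both substrates read zero.

At the grey pace your flask would spend its budget in 5.07 d, well before 10 d, so I expected the excess to stop climbing there.

What remained was the excess at that conversion. The grey run read 13.4% at 33.0% converted, and the red run 31.8% at 56.0%. Between these readings, at the budget, I took 23.0%, below the level asked, so my answer was no.

The forecast, made from the same runs, said no with a top of 25%, higher than my figure, holding that “the impurity appears to consume one equivalent of reagent”.

The flask gave no and a top of 24.0%.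

    partner + catalyst + right-handed substrate → catalyst + right-handed product (k = 3.50 × 10⁵ M⁻² h⁻¹)
    partner + catalyst + left-handed substrate → catalyst + left-handed product (k = 7.80 × 10⁵ M⁻² h⁻¹)
    partner + protic impurity → quenched reagent (k = 270 M⁻¹ h⁻¹)
    solid reagent ⇌ partner, rate k4*(cs4 - [partner]) while solid is left; crystals form when [partner] > cs4 (solubility = 2.50 mM, k = 0.130 h⁻¹)

At 1.75 d the partner, the dissolved form of the solid reagent, had a half-life in your flask of 0.50 h by the step with the left-handed substrate taken by itself, far shorter than the 1.75 d by which half of the dissolving up to 10 d was done. At that moment your flask made it 1.00 times as fast as it used it, each step taken net. In your flask the solid reagent, the limiting reagent, stood at 0% of its charge at 5.00 d, with products of 45.9% of the two substrates charged against the budget of 45.0%. A further flask with 45 mM of solid reagent had a budget of 87.3%; it held 87.3% as products at 10.0 d, and its top excess was 73.0%.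

The data were generated by integration with made-up constants; scatter was added.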